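A small charge of free catalyst, 1.0 mM, works through 0.121 M of reagent in this flask, with 0.30 mM of impurity beside it and each hand of substrate at 0.11 M.

in all of them: reagent 0.121 M; impurity 0.30 mM

| run | left-handed substrate | right-handed substrate | free catalyst | remark |
|---|---|---|---|---|
| noon | 0.055 M | 0.055 M | 1 mM | run made earlier |
| autumn | 0.22 M | 0.22 M | 1 mM | run made earlier |
| flask | 0.11 M | 0.11 M | 1.0 mM |  |

| run | time / h | left-handed product / % | left-handed substrate / % |
|---|---|---|---|
| noon | 0.200 | 1.6 | 48.1 |
| noon | 0.667 | 5.2 | 45.2 |
| noon | 1.33 | 8.6 | 40.4 |
| noon | 2.00 | 11.8 | 38.5 |
| noon | 2.50 | 12.8 | 37.2 |
| autumn | 0.200 | 1.2 | 48.4 |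
| autumn | 0.667 | 5.2 | 45.2 |
| autumn | 1.33 | 7.9 | 43.2 |
| autumn | 2.00 | 9.4 | 40.8 |
| autumn | 2.50 | 10.3 | 39.2 |

(scatter of a reading: 0.5 percentage points)

- free catalyst is single-handed; left-handed substrate and right-handed substrate are mirror images of each other, charged as a racemate, each of them at the stated concentration
- no earlier run changes the charge of reagent; that part of a forecast is a guess

* apparent order in reagent when 30% of the left-handed substrate and right-handed substrate together are converted (percent change of the rate of making left-handed product for one percent more reagent charged)

In the first instants c(reagent) stands at its charge. The noon and autumn runs then look alike in percent: left-handed product reads 5.2% and 5.2% at 0.667 h. So the rate follows substrate, about first order.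

In the middle they part. From 1.33 h to 2.50 h the autumn run gains less left-handed product than the noon run, a reading of 0.571 of the noon gain. At one reagent per substrate, which is my assumption, autumn's left-handed product has taken 0.0453 M of reagent by 2.50 h, and noon's 0.0141 M. I read that as reagent falling, and I take the rate as first order in c(reagent). No run varied it, so this is my choice.

Then comes the look at 30% conversion. Against both hands together, reagent is the limiting reagent. At one reagent per substrate, that conversion uses 0.0660 M, so by my count 0.0550 M stands. At fixed conversion, substrate and products stand the same whatever reagent was charged, and I take the catalyst's state to follow conversion too. By my reckoning, extra charge then adds in full to what stands at the look. The charge over what stands there, 2.20, is the lever: one percent more charge gives that many percent more c(reagent), and so more rate. The catalyst is a small correction. If each catalyst took one reagent, that would cost 1.0 mM, 1.82% of what stands, and the lever would go to 2.24.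

The forecast has the same leverage, 2.2, but takes a local order of about 0.5 where I take 1, so its order of 1.1, with a range from 0.2 to 2.3 and called “largely a guess”, stands below my 2.20.

The flask gives 2.2, as the lever has it.

    reagent + free catalyst → spent catalyst A (k = 0.0310 /M/min)
    free catalyst + impurity → spent catalyst B (k = 706 /M/min)
    reagent + free catalyst + right-handed substrate → free catalyst + right-handed product (k = 12.9 /M²/min)
    reagent + free catalyst + left-handed substrate → free catalyst + left-handed product (k = 33.4 /M²/min)

The flask reaches 30% conversion at 8.83 h, making left-handed product at 0.00144 M/h. The inverse of the lever puts reagent there at 45.5% of its charge, between 68.4% at 2.50 h and 32.4% at 25.0 h. For the noon recipe at the same conversion, the lever is 1.38.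

The numbers in the tables were computed for an exercise; noise was put on by code.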